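**Retrosynthetic overview**

1. Target 22 is a heliangolide (germacrane numbering throughout): cyclodecene C1–C10 with a cis (4Z) ring alkene, a trans-fused α-methylene-γ-lactone (O–C6–C7–C11–C12), a C1–C10 oxirane carrying C14–OH, and an isobutyrate on C8.
2. The ten-membered ring is closed last by ring-closing metathesis at C4=C5; just before it, the C1–C10 oxirane comes from Sharpless epoxidation of the C14 allylic alcohol.
3. The lactone ring is cut at C7–C11. The enabling feature is that the C8 oxygen sits on the carbon exocyclic to the lactone at C7, anti to the C7–C11 ring bond, while C11 carries the C13 methylene conjugated to C12=O, whose ester oxygen is on C6. This is the retron of an acrylate α-carbon opening a trans-7,8-oxirane that lies erythro to the C6 acrylate (phosphine-catalysed Morita–Baylis–Hillman-type alkylation).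
4. The erythro epoxy alcohol comes from an (R,E)-alkenyl vinyl carbinol. C6 is the one centre set by catalysis from achiral material (asymmetric alkynylation of acrolein, then Red-Al); C7 and C8 are relayed from it in a matched Sharpless epoxidation and in the key step.
5. The C1=C10 geometry comes from a Still–Gennari olefination of 4-methylpent-4-enal. Ring order: C7–C8 oxirane → γ-lactone (oxirane consumed) → C1–C10 oxirane → cyclodecene.

Key step: step 10

Assumption: (S,S)-ProPhenol is taken as the ligand antipode that sends the alkynylzinc to the Si face of acrolein (R carbinol); if the sense is opposite the (R,R)-ligand is used, and any shortfall in ee is corrected by the matched epoxidation of step 8.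

**Route**

Step 1
Reactants: 1 4-methylpent-4-en-1-ol
Product: 2 4-methylpent-4-enal
Conditions: TEMPO (10 mol %), PhI(OAc)2 (1.1 equiv), CH2Cl2, rt; distilled and used at once
Reagents that add atoms: none
Why: Oxoammonium (TEMPO/PhI(OAc)2) oxidation of a primary alcohol should stop at the aldehyde and leave the 1,1-disubstituted alkene untouched.

Step 2
Reactants: 3 methyl 2-[bis(2,2,2-trifluoroethoxy)phosphoryl]acetate (1.5 equiv); 4 propargyl bromide
Product: 5 methyl 2-[bis(2,2,2-trifluoroethoxy)phosphoryl]pent-4-ynoate (racemic)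
Conditions: NaH, THF/DMF, 0 °C → rt
Reagents that add atoms: none
Why: SN2 C-alkylation of the stabilised phosphonoacetate carbanion by a primary propargylic bromide, with the excess of 3 holding back dialkylation.

Step 3
Reactants: 5 methyl 2-[bis(2,2,2-trifluoroethoxy)phosphoryl]pent-4-ynoate; 2 4-methylpent-4-enal
Product: 6 methyl (2Z)-6-methyl-2-(prop-2-yn-1-yl)hepta-2,6-dienoate
Conditions: KHMDS, 18-crown-6, THF, −78 °C
Reagents that add atoms: none
Why: Still–Gennari olefination, in which the electron-poor trifluoroethyl phosphonate with a dissociated potassium counter-ion should give the kinetic (Z)-trisubstituted enoate, placing the ester carbon (future C14) cis to the C2 chain and the propargyl carbon (C9) trans to it.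

Step 4
Reactants: 6 methyl (2Z)-6-methyl-2-(prop-2-yn-1-yl)hepta-2,6-dienoate
Product: 7 (2Z)-6-methyl-2-(prop-2-yn-1-yl)hepta-2,6-dien-1-ol
Conditions: DIBAL-H (2.3 equiv), CH2Cl2, −78 °C; Rochelle salt
Reagents that add atoms: none
Why: 1,2-Reduction of the enoate by DIBAL-H at low temperature should give the allylic alcohol without touching the terminal alkyne or the alkene geometry.

Step 5
Reactants: 7 (2Z)-6-methyl-2-(prop-2-yn-1-yl)hepta-2,6-dien-1-ol
Product: 8 tert-butyl(dimethyl){[(2Z)-6-methyl-2-(prop-2-yn-1-yl)hepta-2,6-dien-1-yl]oxy}silane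
Conditions: TBSCl, imidazole, DMF, 0 °C → rt
Reagents that add atoms: tert-butyldimethylsilyl chloride (TBSCl), CC(C)(C)[Si](C)(C)Cl
Why: Standard imidazole-promoted silylation of a primary alcohol, which keeps C14–OH masked through both acylations.

Step 6
Reactants: 8 tert-butyl(dimethyl){[(2Z)-6-methyl-2-(prop-2-yn-1-yl)hepta-2,6-dien-1-yl]oxy}silane; 9 acrolein (2 equiv, slow addition)
Product: 10 (3R,7Z)-7-({[tert-butyl(dimethyl)silyl]oxy}methyl)-11-methyldodeca-1,7,11-trien-4-yn-3-ol
Conditions: Me2Zn (2 equiv), (S,S)-ProPhenol (20 mol %), Ph3P=O (40 mol %), toluene, 0 °C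
Reagents that add atoms: none
Why: Zinc–ProPhenol-catalysed asymmetric alkynylation of an enal, in which the alkynylzinc held in the dinuclear zinc pocket should add to the Si face of acrolein and set C6 as R.

Step 7
Reactants: 10 (3R,7Z)-7-({[tert-butyl(dimethyl)silyl]oxy}methyl)-11-methyldodeca-1,7,11-trien-4-yn-3-ol
Product: 11 (3R,4E,7Z)-7-({[tert-butyl(dimethyl)silyl]oxy}methyl)-11-methyldodeca-1,4,7,11-tetraen-3-ol
Conditions: Red-Al (2.5 equiv), THF, 0 °C → rt; Rochelle salt
Reagents that add atoms: none
Why: Alkoxide-directed trans-hydroalumination of the propargylic alcohol followed by protonolysis should give only the (E)-C7=C8 alkene and leaves C6 untouched.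

Step 8
Reactants: 11 (3R,4E,7Z)-7-({[tert-butyl(dimethyl)silyl]oxy}methyl)-11-methyldodeca-1,4,7,11-tetraen-3-ol
Product: 12 (1R)-1-[(2R,3R)-3-{(2Z)-2-({[tert-butyl(dimethyl)silyl]oxy}methyl)-6-methylhepta-2,6-dien-1-yl}oxiran-2-yl]prop-2-en-1-ol
Conditions: Ti(OiPr)4 (0.3 equiv), D-(−)-DIPT (0.36 equiv), t-BuOOH (1.5 equiv), 4 Å MS, CH2Cl2, −20 °C
Reagents that add atoms: tert-butyl hydroperoxide, CC(C)(C)OO
Why: Sharpless asymmetric epoxidation in its matched kinetic-resolution mode, in which the D-(−)-tartrate titanium complex should epoxidise the (E)-C7=C8 alkene of the (R)-carbinol far faster than the vinyl group and give the erythro (anti) epoxy alcohol, so that C7 and C8 are set by C6 and the ligand together while the silylated C1=C10 alkene, not being an allylic alcohol, is ignored.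

Step 9
Reactants: 12 (1R)-1-[(2R,3R)-3-{(2Z)-2-({[tert-butyl(dimethyl)silyl]oxy}methyl)-6-methylhepta-2,6-dien-1-yl}oxiran-2-yl]prop-2-en-1-ol; 13 acryloyl chloride
Product: 14 (1R)-1-[(2S,3R)-3-{(2Z)-2-({[tert-butyl(dimethyl)silyl]oxy}methyl)-6-methylhepta-2,6-dien-1-yl}oxiran-2-yl]prop-2-en-1-yl prop-2-enoate
Conditions: i-Pr2NEt, BHT (trace), CH2Cl2, −78 → 0 °C
Reagents that add atoms: none
Why: O-Acylation of the secondary alcohol with an acid chloride under a hindered amine base at low temperature should proceed without Payne rearrangement or polymerisation; the oxirane descriptor changes only because the priorities change.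

Step 10
Reactants: 14 (1R)-1-[(2S,3R)-3-{(2Z)-2-({[tert-butyl(dimethyl)silyl]oxy}methyl)-6-methylhepta-2,6-dien-1-yl}oxiran-2-yl]prop-2-en-1-yl prop-2-enoate
Product: 17 (4R,5R)-5-ethenyl-4-[(1R,3Z)-3-({[tert-butyl(dimethyl)silyl]oxy}methyl)-1-hydroxy-7-methylocta-3,7-dien-1-yl]-3-methylideneoxolan-2-one, via phosphonium enolate 15 (not isolated), via phosphonio lactone alkoxide 16 (not isolated)
Conditions: PMe3 (0.5 equiv), t-BuOH/THF 1:1 (0.02 M), BHT (trace), rt → 40 °C
Reagents that add atoms: none
Why: Proposed new method: PMe3 adds reversibly to C13 of the acrylate to give the phosphonium enolate 15, whose α-carbon C11 attacks C7 of the neighbouring oxirane from the rear (t-BuOH hydrogen-bonds the oxirane oxygen) to give the lactone alkoxide 16, after which the C8 alkoxide removes the C11 proton through a six-membered transition state and E1cB loss of PMe3 restores the exocyclic C11=C13 alkene and the catalyst. The closest known reaction type is the phosphine-mediated intramolecular Morita–Baylis–Hillman alkylation of enones by tethered epoxides and alkyl halides; new here are the acrylate ester as acceptor and a tether that runs through the ester oxygen, so that the ring formed is the lactone. The γ-lactone closes in the 5-exo-tet mode (ring atoms C11, C12, O, C6, C7, with the breaking C7–O bond exocyclic), which should be preferred over 6-endo attack at C8. C7 is set by SN2 inversion and C8 keeps its oxirane configuration, so the erythro trans-epoxy ester is translated stereospecifically into the trans-6,7-disubstituted lactone with the C8 hydroxyl anti to the new C7–C11 bond, while C6 is untouched and the transient C11 centre is erased on elimination. The step needs intramolecular alkylation to outrun Rauhut–Currier dimerisation and 6-endo opening, which should be secured by high dilution, by free rotation about C6–C7 in the acyclic substrate (rear-side trajectory within reach) and by the loss of ester resonance in the ketene-acetal-like enolate 15 (s-cis geometry accessible); the vinyl group, the two remote alkenes and the silyl ether are inert to PMe3.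

Step 11
Reactants: 17 (4R,5R)-5-ethenyl-4-[(1R,3Z)-3-({[tert-butyl(dimethyl)silyl]oxy}methyl)-1-hydroxy-7-methylocta-3,7-dien-1-yl]-3-methylideneoxolan-2-one; 18 isobutyric anhydride
Product: 19 (1R,3Z)-3-({[tert-butyl(dimethyl)silyl]oxy}methyl)-1-[(2R,3R)-2-ethenyl-4-methylidene-5-oxooxolan-3-yl]-7-methylocta-3,7-dien-1-yl 2-methylpropanoate
Conditions: Et3N, DMAP (10 mol %), CH2Cl2, 0 °C → rt
Reagents that add atoms: none
Why: DMAP-catalysed acyl transfer to the only free hydroxyl (C8–OH) should install the isobutyrate with retention at C8.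

Step 12
Reactants: 19 (1R,3Z)-3-({[tert-butyl(dimethyl)silyl]oxy}methyl)-1-[(2R,3R)-2-ethenyl-4-methylidene-5-oxooxolan-3-yl]-7-methylocta-3,7-dien-1-yl 2-methylpropanoate
Product: 20 (1R,3Z)-1-[(2R,3R)-2-ethenyl-4-methylidene-5-oxooxolan-3-yl]-3-(hydroxymethyl)-7-methylocta-3,7-dien-1-yl 2-methylpropanoate
Conditions: HF·pyridine, pyridine, THF, 0 °C → rt
Reagents that add atoms: none
Why: Buffered fluoride desilylation of the primary allylic silyl ether should spare the ester, the lactone and the conjugate acceptor, and no oxirane is present at this stage.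

Step 13
Reactants: 20 (1R,3Z)-1-[(2R,3R)-2-ethenyl-4-methylidene-5-oxooxolan-3-yl]-3-(hydroxymethyl)-7-methylocta-3,7-dien-1-yl 2-methylpropanoate
Product: 21 (1R)-1-[(2R,3R)-2-ethenyl-4-methylidene-5-oxooxolan-3-yl]-2-[(2S,3R)-2-(hydroxymethyl)-3-(3-methylbut-3-en-1-yl)oxiran-2-yl]ethyl 2-methylpropanoate
Conditions: Ti(OiPr)4 (0.5 equiv), L-(+)-DET (0.6 equiv), t-BuOOH (2 equiv), 4 Å MS, CH2Cl2, −20 °C
Reagents that add atoms: tert-butyl hydroperoxide, CC(C)(C)OO
Why: Sharpless asymmetric epoxidation of the 2,3-disubstituted C14 allylic alcohol, in which the L-(+)-tartrate titanium complex should deliver oxygen under reagent control to give C1 R and C10 S, the alkene geometry (C14 cis to C2) becoming the trans-ring oxirane, while the vinyl, the 1,1-disubstituted and the electron-poor exocyclic alkenes are not substrates.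

Step 14
Reactants: 21 (1R)-1-[(2R,3R)-2-ethenyl-4-methylidene-5-oxooxolan-3-yl]-2-[(2S,3R)-2-(hydroxymethyl)-3-(3-methylbut-3-en-1-yl)oxiran-2-yl]ethyl 2-methylpropanoate
Product: 22 CNP0247143.1 (1R,4Z,6R,7R,8R,10S)-1,10-epoxy-14-hydroxy-8-(2-methylpropanoyloxy)germacra-4,11(13)-dien-12,6-olide
Conditions: Hoveyda–Grubbs II (15 mol %), toluene (0.5 mM), 80 °C, argon sparge
Reagents that add atoms: none
Why: Ring-closing metathesis between the C5 vinyl group and the C4 1,1-disubstituted alkene, in which the trans-lactone and the trans-oxirane pre-organise the chain, loss of ethylene drives the closure, and the strain of a ten-membered ring should make the cis (4Z) ring alkene the product; the oxirane has already removed the C1=C10 alkene that could otherwise close a cyclohexene.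

**Compound list**

1 | 4-methylpent-4-en-1-ol | C=C(C)CCCO | starting material
2 | 4-methylpent-4-enal | C=C(C)CCC=O | intermediate
3 | methyl 2-[bis(2,2,2-trifluoroethoxy)phosphoryl]acetate | COC(=O)CP(=O)(OCC(F)(F)F)OCC(F)(F)F | starting material
4 | propargyl bromide (3-bromoprop-1-yne) | C#CCBr | starting material
5 | methyl 2-[bis(2,2,2-trifluoroethoxy)phosphoryl]pent-4-ynoate (racemic) | COC(=O)C(CC#C)P(=O)(OCC(F)(F)F)OCC(F)(F)F | intermediate
6 | methyl (2Z)-6-methyl-2-(prop-2-yn-1-yl)hepta-2,6-dienoate | COC(=O)/C(CC#C)=C\CCC(C)=C | intermediate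
7 | (2Z)-6-methyl-2-(prop-2-yn-1-yl)hepta-2,6-dien-1-ol | OC/C(CC#C)=C\CCC(C)=C | intermediate
8 | tert-butyl(dimethyl){[(2Z)-6-methyl-2-(prop-2-yn-1-yl)hepta-2,6-dien-1-yl]oxy}silane | CC(C)(C)[Si](C)(C)OC/C(CC#C)=C\CCC(C)=C | intermediate
9 | acrolein (prop-2-enal) | C=CC=O | starting material
10 | (3R,7Z)-7-({[tert-butyl(dimethyl)silyl]oxy}methyl)-11-methyldodeca-1,7,11-trien-4-yn-3-ol | C=C[C@@H](O)C#CC/C(CO[Si](C)(C)C(C)(C)C)=C/CCC(C)=C | intermediate
11 | (3R,4E,7Z)-7-({[tert-butyl(dimethyl)silyl]oxy}methyl)-11-methyldodeca-1,4,7,11-tetraen-3-ol | C=C[C@@H](O)/C=C/C/C(CO[Si](C)(C)C(C)(C)C)=C/CCC(C)=C | intermediate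
12 | (1R)-1-[(2R,3R)-3-{(2Z)-2-({[tert-butyl(dimethyl)silyl]oxy}methyl)-6-methylhepta-2,6-dien-1-yl}oxiran-2-yl]prop-2-en-1-ol (erythro, trans-oxirane) | C=C[C@@H](O)[C@H]1O[C@@H]1C/C(CO[Si](C)(C)C(C)(C)C)=C/CCC(C)=C | intermediate
13 | acryloyl chloride | C=CC(=O)Cl | starting material
14 | (1R)-1-[(2S,3R)-3-{(2Z)-2-({[tert-butyl(dimethyl)silyl]oxy}methyl)-6-methylhepta-2,6-dien-1-yl}oxiran-2-yl]prop-2-en-1-yl prop-2-enoate | C=C[C@@H](OC(=O)C=C)[C@H]1O[C@@H]1C/C(CO[Si](C)(C)C(C)(C)C)=C/CCC(C)=C | intermediate
15 | phosphonium enolate: zwitterion of 14 with PMe3 on C13 and the ester enolate at C11/C12 (configuration of 14) | C=C[C@@H](OC([O-])=CC[P+](C)(C)C)[C@H]1O[C@@H]1C/C(CO[Si](C)(C)C(C)(C)C)=C/CCC(C)=C | intermediate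
16 | phosphonio lactone alkoxide: γ-lactone with CH2PMe3+ on C11 (both epimers) and the C8 alkoxide (configuration of 17 at C6, C7, C8) | C=C[C@H]1OC(=O)C(C[P+](C)(C)C)[C@@H]1[C@H]([O-])C/C(CO[Si](C)(C)C(C)(C)C)=C/CCC(C)=C | intermediate
17 | (4R,5R)-5-ethenyl-4-[(1R,3Z)-3-({[tert-butyl(dimethyl)silyl]oxy}methyl)-1-hydroxy-7-methylocta-3,7-dien-1-yl]-3-methylideneoxolan-2-one | C=C[C@H]1OC(=O)C(=C)[C@@H]1[C@H](O)C/C(CO[Si](C)(C)C(C)(C)C)=C/CCC(C)=C | intermediate
18 | isobutyric anhydride | CC(C)C(=O)OC(=O)C(C)C | starting material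
19 | (1R,3Z)-3-({[tert-butyl(dimethyl)silyl]oxy}methyl)-1-[(2R,3R)-2-ethenyl-4-methylidene-5-oxooxolan-3-yl]-7-methylocta-3,7-dien-1-yl 2-methylpropanoate | C=C[C@H]1OC(=O)C(=C)[C@@H]1[C@H](OC(=O)C(C)C)C/C(CO[Si](C)(C)C(C)(C)C)=C/CCC(C)=C | intermediate
20 | (1R,3Z)-1-[(2R,3R)-2-ethenyl-4-methylidene-5-oxooxolan-3-yl]-3-(hydroxymethyl)-7-methylocta-3,7-dien-1-yl 2-methylpropanoate | C=C[C@H]1OC(=O)C(=C)[C@@H]1[C@H](OC(=O)C(C)C)C/C(CO)=C/CCC(C)=C | intermediate
21 | (1R)-1-[(2R,3R)-2-ethenyl-4-methylidene-5-oxooxolan-3-yl]-2-[(2S,3R)-2-(hydroxymethyl)-3-(3-methylbut-3-en-1-yl)oxiran-2-yl]ethyl 2-methylpropanoate | C=C[C@H]1OC(=O)C(=C)[C@@H]1[C@H](OC(=O)C(C)C)C[C@@]2(CO)O[C@@H]2CCC(C)=C | intermediate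
22 | CNP0247143.1, (1R,4Z,6R,7R,8R,10S)-1,10-epoxy-14-hydroxy-8-(2-methylpropanoyloxy)germacra-4,11(13)-dien-12,6-olide | C=C1C(=O)O[C@@H]2/C=C(/C)CC[C@H]3O[C@]3(CO)C[C@@H](OC(=O)C(C)C)[C@@H]12 | target

**Count**

Total steps: 14. Longest linear sequence: 13 (step 1 or step 2, then steps 3–14).

**Steps most likely to fail**

Step 10 (proposed new method). The phosphonium enolate may add and revert without ever alkylating the oxirane, because ring closure through the ester is slow, so that intermolecular Rauhut–Currier oligomerisation takes over; attack at C8 (6-endo) would be a second failure mode. The fallback uses known reaction types and sets out from 12. Esterification with diethylphosphonoacetic acid (DCC, DMAP, CH2Cl2) should give the phosphonoacetate ester F1. Deprotonation with KOtBu in THF (0 °C → rt) gives a stabilised carbanion that opens the oxirane at C7 in the same 5-exo mode, with the same inversion, to give the α-phosphono lactone F2. Paraformaldehyde added to the same flask then effects Horner–Wadsworth–Emmons methylenation, and the route is rejoined at 17.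

Step 14. Cross-metathesis oligomerisation may compete with closure of the strained ring, and the ruthenium alkylidene may be captured unproductively by the conjugated exocyclic alkene of the lactone, so that the hindered 1,1-disubstituted alkene is never engaged. The fallback sets out from 21 and takes the conjugated alkene out of play. Conjugate addition of thiophenol (Et3N cat., THF) should give the sulfide F3, whose sp3 C11 also relaxes the lactone. Ring-closing metathesis of F3 under the conditions of step 14 gives the macrocyclic sulfide F4. Oxidation with NaIO4 (MeOH/H2O, 0 °C) gives the sulfoxide F5, and thermal syn-elimination (toluene, 90 °C, CaCO3), which can only involve the C11 hydrogen, regenerates the methylene and gives 22.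

Step 6. Acrolein may polymerise under the zinc alkoxide conditions and the facial selectivity may be poor with so small an enal. The fallback sets out from 8 and sets C6 by resolution instead of by addition. Lithiation (n-BuLi, THF, −78 °C) and addition to acrolein should give the racemic carbinol F6, and Red-Al reduction the racemic (E)-dienol F7. Sharpless kinetic resolution of F7 (Ti(OiPr)4, D-(−)-DIPT, 0.55 equiv t-BuOOH, −20 °C) should epoxidise only the (R)-enantiomer and deliver 12, where the route is rejoined; the unreacted (S)-alcohol is separated by chromatography.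

**Further compounds**

F1 | step 10 | (1R)-1-[(2S,3R)-3-{(2Z)-2-({[tert-butyl(dimethyl)silyl]oxy}methyl)-6-methylhepta-2,6-dien-1-yl}oxiran-2-yl]prop-2-en-1-yl 2-(diethoxyphosphoryl)acetate | C=C[C@@H](OC(=O)CP(=O)(OCC)OCC)[C@H]1O[C@@H]1C/C(CO[Si](C)(C)C(C)(C)C)=C/CCC(C)=C
F2 | step 10 | diethyl {(4R,5R)-5-ethenyl-4-[(1R,3Z)-3-({[tert-butyl(dimethyl)silyl]oxy}methyl)-1-hydroxy-7-methylocta-3,7-dien-1-yl]-2-oxooxolan-3-yl}phosphonate (C3 epimers) | C=C[C@H]1OC(=O)C(P(=O)(OCC)OCC)[C@@H]1[C@H](O)C/C(CO[Si](C)(C)C(C)(C)C)=C/CCC(C)=C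
F3 | step 14 | (1R)-1-{(2R,3R)-2-ethenyl-5-oxo-4-[(phenylsulfanyl)methyl]oxolan-3-yl}-2-[(2S,3R)-2-(hydroxymethyl)-3-(3-methylbut-3-en-1-yl)oxiran-2-yl]ethyl 2-methylpropanoate (C4 epimers) | C=C[C@H]1OC(=O)C(CSc2ccccc2)[C@@H]1[C@H](OC(=O)C(C)C)C[C@@]3(CO)O[C@@H]3CCC(C)=C
F4 | step 14 | (1R,4Z,6R,7R,8R,10S)-1,10-epoxy-14-hydroxy-8-(2-methylpropanoyloxy)-13-(phenylsulfanyl)germacr-4-en-12,6-olide (C11 epimers) | O=C1O[C@@H]2/C=C(/C)CC[C@H]3O[C@]3(CO)C[C@@H](OC(=O)C(C)C)[C@H]2C1CSc1ccccc1
F5 | step 14 | S-oxide of F4, (1R,4Z,6R,7R,8R,10S)-1,10-epoxy-14-hydroxy-8-(2-methylpropanoyloxy)-13-(phenylsulfinyl)germacr-4-en-12,6-olide (epimers at C11 and sulfur) | O=C1O[C@@H]2/C=C(/C)CC[C@H]3O[C@]3(CO)C[C@@H](OC(=O)C(C)C)[C@H]2C1CS(=O)c1ccccc1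
F6 | step 6 | rac-(7Z)-7-({[tert-butyl(dimethyl)silyl]oxy}methyl)-11-methyldodeca-1,7,11-trien-4-yn-3-ol | C=CC(O)C#CC/C(CO[Si](C)(C)C(C)(C)C)=C/CCC(C)=C
F7 | step 6 | rac-(4E,7Z)-7-({[tert-butyl(dimethyl)silyl]oxy}methyl)-11-methyldodeca-1,4,7,11-tetraen-3-ol | C=CC(O)/C=C/C/C(CO[Si](C)(C)C(C)(C)C)=C/CCC(C)=C
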